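## Structural features

The target (30) is a germacranolide: a cyclodeca-1(10),4-diene (ring carbons C1–C10) with a methyl group on C4, a hydroxymethyl group (C14) on C10, an acetate on C2, a methacrylate on C8 and an α-methylene-γ-butyrolactone (C11–C13) fused across C6–C7 through the C6 oxygen. Both ring alkenes are trisubstituted and ring-cis: C2 and C9 are cis across C1=C10 (E by the sequence rules, because C14 outranks C9), and C3 and C6 are cis across C4=C5 (Z). C6 (R), C7 (R) and C8 (R) form a contiguous triad (H6/H7 anti, so the lactone is trans-fused; H7/H8 syn), whereas C2 (S) stands alone with an alkene on either side and cannot be set by relay from the triad. The fragile groups are the α-methylene lactone and the methacrylate (Michael acceptors), the allylic C–O bonds at C2 and C6, a free 8-hydroxyl in late intermediates (cis to C11, able to translactonise) and the medium ring itself; O2, O8 and O14 must end as acetate, methacrylate and free hydroxyl without migration. The real difficulty is the combination of two geometrically defined trisubstituted alkenes, a remote carbinol of fixed configuration, and closure of a ten-membered ring with control at C6 and C7. The key step uses the run O2–C2–C3–C4=C5–C6: with C6 at the carboxyl level this is a 4-methyl-5,6-dihydropyran-2-one, which can exist only with the ring-cis C4=C5 geometry, so a vinylogous aldol at C2–C3 followed by lactonisation of O2 fixes C2 and the alkene together. The run O8–C8–C9–C10=C1–C2 has the same pattern, so the second alkene is reachable by the same move.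

## Logic of the disconnections

30 ⇒ 29 ⇒ 28 ⇒ 27. The O14–Si bond, the O8 acyl bond and the O8–Si bond are cut in that order. The three oxygens must be told apart, and the two Michael acceptors should appear as late as possible. This leaves one macrocyclic lactone, 27, with two silyl ethers of different stability. The forward steps need clean removal of a secondary TBS ether beside a primary TBDPS ether, and acylation of O8 before it can attack the lactone carbonyl.

27 ⇒ 25. The C6–C7 bond and the O6–C12 acyl bond are cut. This is the only place where the carbocycle and the lactone open together, to an aldehyde and a 2-(bromomethyl)acrylate (via 26). The gain is an acyclic chain with only C2 and C8 as stereocentres. The forward step must form a ten-membered ring, give the anti C6/C7 array, and add to the C7 face that puts C11 cis to O8.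

25 ⇒ 24 ⇒ 23 ⇒ 21 + 22. The C7–C11 bond is cut after undoing the allylic transposition (C13–Br back to C7–OH) and returning the C6 aldehyde to its amide. The three-carbon lactone unit then comes from 22, and the sensitive cis-enal exists for one step only. The forward steps need a hindered α-silyloxy aldehyde to couple without epimerising C8, and hydride to attack the amide alone.

21 ⇒ 20 ⇒ 19 ⇒ 18 ⇒ 17. These are functional-group changes only: C7 aldehyde back to its PMB ether, O2 acetate back to hydroxyl, amide back to the lactone. Lactone 17 stores C6 at the carboxyl level and locks C4=C5 as ring-cis. The forward ring opening must not isomerise the alkene, and O2 must be capped before it can relactonise.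

17 ⇒ 12 + 14 (key step). The C2–C3 bond and the O2–C6 acyl bond are cut. The C2 stereocentre and the C4=C5 geometry are traced to one catalyst-controlled aldol and one ring closure, leaving an enal and a five-carbon dienolate. The forward step needs γ-attack, 1,2-addition, one aldehyde face, and convergence of both enoate isomers on the lactone.

12 ⇒ 11 ⇒ 10 ⇒ 9. The enal is returned through the amide to lactone 9, which holds C1=C10 ring-cis in the same way. The forward steps need ring opening without isomerisation, protection of O8 under neutral conditions, and reduction that stops at the aldehyde.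

9 ⇒ 5 + 6, then 5 ⇒ 4 ⇒ 2 + 3 ⇒ 1, and 14 ⇒ 13. The C8–C9 bond and the O8–C2 acyl bond are cut, repeating the key construction on a two-carbon aldehyde. The dienolate goes back to an enoate made by olefination of a protected hydroxyketone. Everything then comes from small purchasable pieces. The forward steps need the enoate isomer with its methyl group cis to the ester, so that only that methyl is deprotonated, and control of the aldehyde face by chelation.

## Other disconnections considered

Alternative 1: The cut removes both C–O bonds at C2 and C14 and leads back to diene A2 (C14=C10–C1=C2). The forward step would be a 1,4-diacetoxylation with Pd(OAc)2 (divalent palladium), benzoquinone and LiOAc in acetic acid, giving diacetate A1. Acetate would add at C14, a π-allyl complex would span C10–C1–C2, and a second acetate would add at C2. Selective cleavage of the primary acetate would then give 30.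
- In its favour: two oxygen functions and one stereocentre would appear at the very end from a hydrocarbon-like diene. C2 and C14 would need no protecting groups, and on that count it is better than the chosen plan.
- Against it: the C2 configuration and the new C1=C10 geometry would depend only on the conformation of the macrocycle. The C4=C5 alkene, the methacrylate and the methylene lactone can compete for palladium. The final step must distinguish a primary from a secondary allylic acetate beside two other esters. A2 still has to be made, with the C6–C8 triad and the ten-membered ring.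
- Comparison: the chosen plan sets C2 by catalyst and the alkene geometry by a lactone template, while Alternative 1 leaves both to the substrate. Functional-group tolerance is about equal. Step economy could be equal or better only if A2 were easy to reach, which is not evident.

Alternative 2: The cut removes C7–C11 and O6–C12 and leads back to hydrogen malonate A4, a ten-membered ring with a C4=C5–C6=C7 diene. In the forward step Mn(OAc)3 (trivalent manganese, regenerable at an anode) in acetic acid would generate the malonyl radical. The radical would close 5-exo on C7, the allylic radical would be oxidised, and the free carboxyl would capture C6, giving bis-lactone A3. Selective opening of the C8 lactone and decarboxylative methylenation would then have to follow.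
- In its favour: the tether from O8 delivers C11 to the face of O8, so the C7/C8 relationship is secured intramolecularly. This is better than the chosen plan, where that relationship rests on the ring-closing allylation. Two rings, two bonds and three centres would be made in one operation.
- Against it: the ring must already exist and no ring construction is offered. The triene invites transannular radical closure, capture at C4 in place of C6, and loss of C4=C5 geometry in the allylic intermediate. The two carbonyls on C11 must afterwards be told apart and one carbon removed.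
- Comparison: the structure-building power per step is higher, but the selectivity rests on radical and cation behaviour in a flexible ring, not on a catalyst. Step economy after the key step is worse. The late acylations are the same in both plans.

Alternative 3: The cut is the transannular C1–C6 bond, leading back to the cis-fused bicyclic epoxy alcohol A6. In the forward step KH (or Ti(OiPr)4 as Lewis acid) would trigger a Grob fragmentation. The C6 alkoxide would push out the C1–C6 bond antiperiplanar to the C10–O bond of the spiro-epoxide, giving dienone A5 with C1=C10 formed and O14 freed.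
- In its favour: no high-dilution ring closure is needed, which is better than the chosen plan. The alkene geometry follows stereospecifically from the relative configuration of a rigid bicycle, which is equal to the lactone template as a means of geometry control.
- Against it: A6 carries five stereochemical elements on a decalin and would be long to make. A5 lacks C11–C13 and both C6 and C7 centres. Introducing them means alkylation at C7 next to the C6 ketone, with O8 in the β-position (risk of elimination), followed by a stereoselective reduction at C6 in a flexible ring.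
- Comparison: it solves the ring and one alkene, while the chosen plan solves both alkenes and C2 but leaves the ring closure as its hard step. Overall step economy is worse for Alternative 3.

Key step: step 9

Remarks on the chemistry:
- Atom numbers are the germacrane numbers defined above.
- Aldehyde 6 is assumed to be purchasable.
- Enal 12 is 2E by the sequence rules although its formyl group is cis to the C9 chain (ring-cis in 30); a Z label for this geometry would be wrong.
- The senecioate unit is used as the O-methyl O-silyl ketene acetal 14 and not as a bis-silyl acetal of the acid. A carboxylate is not a Michael acceptor, so a thiolate could not recycle the wrong alkene isomer of a hydroxy acid, whereas it can for an ester.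
- Protecting groups are PMB on O7 (chelation in step 4, removed by DDQ alone), TBS on O8 (put on the hydroxy amide without acid or strong base, and a poor leaving group next to the later allylchromium) and TBDPS on O14 (removed last).

## Route

Step 1
Reactants: 1 hydroxyacetone
Product: 2 1-[(tert-butyldiphenylsilyl)oxy]propan-2-one
Conditions: TBDPSCl, imidazole, CH2Cl2, 0 °C → rt
Reagents that add atoms: tert-butyl(chloro)diphenylsilane, CC(C)(C)[Si](Cl)(c1ccccc1)c1ccccc1
Why: Silylation of a primary alcohol; TBDPS is chosen because it must outlast acid, DDQ and the later selective removal of a TBS group.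

Step 2
Reactants: 2 1-[(tert-butyldiphenylsilyl)oxy]propan-2-one; 3 triethyl phosphonoacetate
Product: 4 ethyl (2E)-4-[(tert-butyldiphenylsilyl)oxy]-3-methylbut-2-enoate (methyl cis to the ester)
Conditions: NaH, THF, 0 °C → rt; the E isomer is separated by chromatography
Reagents that add atoms: none
Why: Horner–Wadsworth–Emmons olefination of a ketone, in which the bulkier silyloxymethyl group should end trans to the ester; only this isomer is carried on because the next step removes a proton from the γ-carbon that is cis to the ester.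

Step 3
Reactants: 4 ethyl (2E)-4-[(tert-butyldiphenylsilyl)oxy]-3-methylbut-2-enoate
Product: 5 {[1-ethoxy-3-({[tert-butyl(diphenyl)silyl]oxy}methyl)buta-1,3-dien-1-yl]oxy}trimethylsilane (ketene acetal geometry immaterial)
Conditions: LiN(iPr)2, THF, −78 °C; Me3SiCl, −78 °C → rt; used crude after removal of LiCl
Reagents that add atoms: chlorotrimethylsilane, C[Si](C)(C)Cl
Why: Kinetic γ-deprotonation of a 3-methylalk-2-enoate occurs at the γ-carbon syn to the ester carbonyl (here the methyl group, the future C9), and O-silylation of the dienolate gives the silyl dienol ether.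

Step 4
Reactants: 5 silyl dienolate; 6 (4-methoxybenzyloxy)acetaldehyde
Product: 9 (6R)-6-{[(4-methoxybenzyl)oxy]methyl}-4-{[(tert-butyldiphenylsilyl)oxy]methyl}-5,6-dihydro-2H-pyran-2-one, via lactonisable 2E hydroxy ester 7 (not isolated), via non-lactonisable 2Z hydroxy ester 8 (not isolated)
Conditions: [Cu((R,R)-Ph-pybox)](SbF6)2 (5 mol %), CH2Cl2, −78 °C; 1 M HCl, THF, 0 °C; then PhSH (0.2 equiv), Cs2CO3 (0.2 equiv), MeCN, 40 °C
Reagents that add atoms: none
Why: Vinylogous Mukaiyama aldol on the five-membered chelate of 6 with the divalent copper catalyst, with γ-attack of the dienolate forming C8–C9; the (S,S) complex is known to send silyl ketene acetals to the Si face of chelated alkoxyacetaldehydes, so the (R,R) ligand is used to reach the Re face (8R). Isomer 7 lactonises (6-exo-trig), and 8 is equilibrated into 7 by reversible conjugate addition of thiophenolate, so the lactone fixes C1=C10 as ring-cis.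

Step 5
Reactants: 9 lactone
Product: 10 (2E,5R)-5-hydroxy-N-methoxy-6-[(4-methoxybenzyl)oxy]-N-methyl-3-{[(tert-butyldiphenylsilyl)oxy]methyl}hex-2-enamide (amide cis to C4)
Conditions: MeNH(OMe)·HCl, AlMe3, CH2Cl2, 0 °C → rt
Reagents that add atoms: N,O-dimethylhydroxylamine hydrochloride, CNOC.Cl
Why: Weinreb aminolysis of a lactone by the aluminium amide; attack is at the acyl carbon only (the β-carbon is fully substituted), so the alkene geometry imposed by the ring is kept.

Step 6
Reactants: 10 hydroxy amide
Product: 11 (2E,5R)-5-[(tert-butyldimethylsilyl)oxy]-N-methoxy-6-[(4-methoxybenzyl)oxy]-N-methyl-3-{[(tert-butyldiphenylsilyl)oxy]methyl}hex-2-enamide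
Conditions: TBSOTf, 2,6-lutidine, CH2Cl2, −78 → 0 °C
Reagents that add atoms: tert-butyldimethylsilyl triflate, CC(C)(C)[Si](C)(C)OS(=O)(=O)C(F)(F)F
Why: Silylation of the secondary alcohol under buffered, non-nucleophilic conditions blocks relactonisation without acid or strong base.

Step 7
Reactants: 11 silyl ether amide
Product: 12 (2E,5R)-5-[(tert-butyldimethylsilyl)oxy]-6-[(4-methoxybenzyl)oxy]-3-{[(tert-butyldiphenylsilyl)oxy]methyl}hex-2-enal (formyl cis to C4; C2 aldehyde, ring-cis C1=C10)
Conditions: iBu2AlH, THF, −78 °C; aq. KNaC4H4O6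
Reagents that add atoms: none
Why: Reduction of a Weinreb amide stops at the chelated tetrahedral intermediate, which releases the enal on work-up; low temperature and neutral work-up guard the geometry.

Step 8
Reactants: 13 methyl 3-methylbut-2-enoate
Product: 14 [(1-methoxy-3-methylbuta-1,3-dien-1-yl)oxy]trimethylsilane
Conditions: LiN(iPr)2, THF, −78 °C; Me3SiCl; distilled
Reagents that add atoms: chlorotrimethylsilane, C[Si](C)(C)Cl
Why: γ-Deprotonation of the senecioate (both γ-carbons are methyl groups) and O-silylation give the known silyl dienol ether.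

Step 9
Reactants: 12 enal; 14 silyl dienolate
Product: 17 (6S)-6-[(1E,4R)-4-[(tert-butyldimethylsilyl)oxy]-5-[(4-methoxybenzyl)oxy]-2-{[(tert-butyldiphenylsilyl)oxy]methyl}pent-1-en-1-yl]-4-methyl-5,6-dihydro-2H-pyran-2-one, via 2Z hydroxy ester 15 (not isolated), via 2E hydroxy ester 16 (not isolated)
Conditions: (S)-BINOL (20 mol %), Ti(OiPr)4 (20 mol %), 4 Å MS, Et2O, −78 → −40 °C; 1 M HCl, THF, 0 °C; then PhSH (0.2 equiv), Cs2CO3 (0.2 equiv), MeCN, 40 °C
Reagents that add atoms: none
Why: Asymmetric vinylogous Mukaiyama aldol followed by lactonisation: the BINOL-bound tetravalent titanium Lewis acid activates enal 12, and dienolate 14 attacks through its terminal CH2 (the future C3) in an open transition state, forming C2–C3 with silyl transfer to the aldolate. The closest known reaction type is the titanium–BINOL (also copper- or silicon-based) catalysed vinylogous Mukaiyama aldol of ester-derived silyl dienolates that ends in a 5,6-dihydropyran-2-one. The new C2 centre is set by the catalyst: the (S)-BINOL complex is expected to expose the Si face of the aldehyde, as this catalyst family does for aldehydes with the O > R > H priority pattern, which gives 2S; C8 is remote and should act as a spectator. The ring closes by 6-exo-trig acyl substitution of the freed O2 on the C6 ester, possible only for 15, in which C3 and C6 are cis across C4=C5. Isomer 16 is returned to the pool by reversible conjugate addition of thiophenolate to its enoate (rotation in the adduct, then retro-Michael), so lactone formation drains both isomers. The step needs 1,2- over 1,4-addition (the β-carbon of 12 is fully substituted), γ- over α-attack (open transition state at the unhindered diene terminus) and one aldehyde face (catalyst). The C1=C10 geometry is safe during the equilibration because that alkene is no longer conjugated after the aldol and cannot accept the thiolate.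

Step 10
Reactants: 17 lactone
Product: 18 (2Z,5S,6E,9R)-9-[(tert-butyldimethylsilyl)oxy]-5-hydroxy-N-methoxy-10-[(4-methoxybenzyl)oxy]-N,3-dimethyl-7-{[(tert-butyldiphenylsilyl)oxy]methyl}deca-2,6-dienamide
Conditions: MeNH(OMe)·HCl, AlMe3, CH2Cl2, 0 °C
Reagents that add atoms: N,O-dimethylhydroxylamine hydrochloride, CNOC.Cl
Why: Weinreb aminolysis as in step 5; C6 stays at the carboxyl level and the ring-cis C4=C5 geometry is carried into the open chain.

Step 11
Reactants: 18 hydroxy amide
Product: 19 (2Z,5S,6E,9R)-5-acetoxy-9-[(tert-butyldimethylsilyl)oxy]-N-methoxy-10-[(4-methoxybenzyl)oxy]-N,3-dimethyl-7-{[(tert-butyldiphenylsilyl)oxy]methyl}deca-2,6-dienamide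
Conditions: Ac2O, Et3N, DMAP (cat.), CH2Cl2, 0 °C
Reagents that add atoms: acetic anhydride, CC(=O)OC(C)=O
Why: DMAP-catalysed acetylation puts the final acetate on O2 while O8 and O14 are silylated, and removes the hydroxyl that could re-form the lactone.

Step 12
Reactants: 19 acetate
Product: 20 (2Z,5S,6E,9R)-5-acetoxy-9-[(tert-butyldimethylsilyl)oxy]-10-hydroxy-N-methoxy-N,3-dimethyl-7-{[(tert-butyldiphenylsilyl)oxy]methyl}deca-2,6-dienamide
Conditions: DDQ, CH2Cl2/pH 7 buffer (10:1), 0 °C
Reagents that add atoms: none
Why: Oxidative cleavage of the PMB ether by DDQ (benzylic oxidation, hydrolysis of the oxocarbenium ion); silyl ethers, acetate and amide are inert, and the neutral buffer suppresses silyl migration from O8.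

Step 13
Reactants: 20 primary alcohol
Product: 21 (2Z,5S,6E,9R)-5-acetoxy-9-[(tert-butyldimethylsilyl)oxy]-N-methoxy-N,3-dimethyl-10-oxo-7-{[(tert-butyldiphenylsilyl)oxy]methyl}deca-2,6-dienamide
Conditions: Dess–Martin periodinane, NaHCO3, CH2Cl2, 0 °C → rt; used at once
Reagents that add atoms: none
Why: Buffered Dess–Martin oxidation gives the α-silyloxy aldehyde without base strong enough to epimerise C8.

Step 14
Reactants: 21 aldehyde; 22 methyl acrylate
Product: 23 methyl (4R,6E,8S,10Z)-8-acetoxy-4-[(tert-butyldimethylsilyl)oxy]-3-hydroxy-12-[methoxy(methyl)amino]-10-methyl-2-methylidene-12-oxo-6-{[(tert-butyldiphenylsilyl)oxy]methyl}dodeca-6,10-dienoate (both C3 epimers)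
Conditions: DABCO (1 equiv), 22 (5 equiv), 1,4-dioxane/H2O (1:1), rt
Reagents that add atoms: none
Why: Morita–Baylis–Hillman reaction forms C7–C11; the α-oxygenated aldehyde is an activated acceptor, the enamide is not a competent Michael acceptor for the amine, and the new carbinol centre is erased in the next step.

Step 15
Reactants: 23 Morita–Baylis–Hillman adduct
Product: 24 methyl (2Z,4R,6E,8S,10Z)-8-acetoxy-2-(bromomethyl)-4-[(tert-butyldimethylsilyl)oxy]-12-[methoxy(methyl)amino]-10-methyl-12-oxo-6-{[(tert-butyldiphenylsilyl)oxy]methyl}dodeca-2,6,10-trienoate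
Conditions: NBS, Me2S, CH2Cl2, −20 → 0 °C
Reagents that add atoms: N-bromosuccinimide, O=C1CCC(=O)N1Br
Why: Corey–Kim-type activation of the allylic alcohol and SN2′ delivery of bromide give the rearranged primary bromide as the usual Z isomer (C8 cis to CH2Br).

Step 16
Reactants: 24 allylic bromide amide
Product: 25 methyl (2Z,4R,6E,8S,10Z)-8-acetoxy-2-(bromomethyl)-4-[(tert-butyldimethylsilyl)oxy]-10-methyl-12-oxo-6-{[(tert-butyldiphenylsilyl)oxy]methyl}dodeca-2,6,10-trienoate
Conditions: Cp2Zr(H)Cl (1.5 equiv), THF, 0 °C → rt, 15 min; silica gel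
Reagents that add atoms: none
Why: Schwartz reduction of a tertiary amide to the aldehyde through a stable zirconium hemiaminal is fast and selective over esters, so acetate and enoate should survive; the cis-enal is released only one step before it is consumed.

Step 17
Reactants: 25 bromo enal
Product: 27 (2S,6R,7S,8R)-2-acetoxy-8-[(tert-butyldimethylsilyl)oxy]-14-[(tert-butyldiphenylsilyl)oxy]germacra-1(10),4,11(13)-trien-12,6-olide with both ring alkenes ring-cis (C7 has the spatial arrangement of 30; the S label is a priority effect of silicon), via macrocyclic hydroxy ester 26 (not isolated)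
Conditions: CrCl2 (8 equiv), THF/DMF (10:1), slow addition to 2 mM, rt; aq. NH4Cl; then PPTS (cat.), CH2Cl2, rt
Reagents that add atoms: none
Why: Nozaki–Hiyama–Kishi-type allylation: divalent chromium turns the bromide into a 2-(methoxycarbonyl)allyl species of trivalent chromium that adds through C7 (SE2′) to the C6 aldehyde in a chair transition state with the C5 and C8 chains pseudo-equatorial, giving the anti adduct 26, which closes to the trans-fused γ-lactone (5-exo-trig). The aldehyde is expected to reach C7 from the face away from the bulky silyloxy group on C8, with C9 (part of the forming ring) near the allyl plane, which places C11 cis to O8; the two cis alkenes bring the chain ends together and the silyl ether is a poor leaving group for vinylogous β-elimination.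

Step 18
Reactants: 27 macrocyclic lactone
Product: 28 (2S,6R,7R,8R)-2-acetoxy-8-hydroxy-14-[(tert-butyldiphenylsilyl)oxy]germacra-1(10),4,11(13)-trien-12,6-olide
Conditions: HF·pyridine, pyridine, THF, 0 °C → rt
Reagents that add atoms: none
Why: Buffered HF·pyridine should cleave the secondary TBS ether well before the primary TBDPS ether; the acidic medium avoids alkoxide-driven translactonisation to O8, and 28 is acylated without delay.

Step 19
Reactants: 28 hydroxy lactone
Product: 29 (2S,6R,7R,8R)-2-acetoxy-8-(methacryloyloxy)-14-[(tert-butyldiphenylsilyl)oxy]germacra-1(10),4,11(13)-trien-12,6-olide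
Conditions: methacrylic anhydride, Et3N, DMAP, CH2Cl2, 0 °C → rt
Reagents that add atoms: methacrylic anhydride, C=C(C)C(=O)OC(=O)C(C)=C
Why: DMAP-catalysed acylation of the only free hydroxyl installs the methacrylate on O8.

Step 20
Reactants: 29 silyl ether
Product: 30 (2S,6R,7R,8R)-2-acetoxy-14-hydroxy-8-(methacryloyloxy)germacra-1(10),4,11(13)-trien-12,6-olide, both ring alkenes ring-cis (target)
Conditions: HF·pyridine (excess), THF, rt
Reagents that add atoms: none
Why: Fluoride-mediated cleavage of the primary TBDPS ether under acidic conditions, which the three esters and both Michael acceptors tolerate.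

## Compound list

1 | hydroxyacetone | CC(=O)CO | starting material
2 | 1-[(tert-butyldiphenylsilyl)oxy]propan-2-one | CC(=O)CO[Si](c1ccccc1)(c1ccccc1)C(C)(C)C | intermediate
3 | triethyl phosphonoacetate | CCOC(=O)CP(=O)(OCC)OCC | starting material
4 | ethyl (2E)-4-[(tert-butyldiphenylsilyl)oxy]-3-methylbut-2-enoate | CCOC(=O)/C=C(\C)CO[Si](c1ccccc1)(c1ccccc1)C(C)(C)C | intermediate
5 | {[1-ethoxy-3-({[tert-butyl(diphenyl)silyl]oxy}methyl)buta-1,3-dien-1-yl]oxy}trimethylsilane | C=C(CO[Si](c1ccccc1)(c1ccccc1)C(C)(C)C)C=C(OCC)O[Si](C)(C)C | intermediate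
6 | (4-methoxybenzyloxy)acetaldehyde | O=CCOCc1ccc(OC)cc1 | starting material
7 | ethyl (2E,5R)-5-hydroxy-6-[(4-methoxybenzyl)oxy]-3-{[(tert-butyldiphenylsilyl)oxy]methyl}hex-2-enoate (ester cis to C4; formed in the flask, step 4) | O[C@@H](COCc1ccc(OC)cc1)C/C(CO[Si](c2ccccc2)(c2ccccc2)C(C)(C)C)=C\C(=O)OCC | intermediate
8 | ethyl (2Z,5R)-5-hydroxy-6-[(4-methoxybenzyl)oxy]-3-{[(tert-butyldiphenylsilyl)oxy]methyl}hex-2-enoate (ester trans to C4; formed in the flask, step 4) | O[C@@H](COCc1ccc(OC)cc1)C/C(CO[Si](c2ccccc2)(c2ccccc2)C(C)(C)C)=C/C(=O)OCC | intermediate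
9 | (6R)-6-{[(4-methoxybenzyl)oxy]methyl}-4-{[(tert-butyldiphenylsilyl)oxy]methyl}-5,6-dihydro-2H-pyran-2-one | COc1ccc(COC[C@H]2CC(CO[Si](c3ccccc3)(c3ccccc3)C(C)(C)C)=CC(=O)O2)cc1 | intermediate
10 | (2E,5R)-5-hydroxy-N-methoxy-6-[(4-methoxybenzyl)oxy]-N-methyl-3-{[(tert-butyldiphenylsilyl)oxy]methyl}hex-2-enamide | O[C@@H](COCc1ccc(OC)cc1)C/C(CO[Si](c2ccccc2)(c2ccccc2)C(C)(C)C)=C\C(=O)N(C)OC | intermediate
11 | (2E,5R)-5-[(tert-butyldimethylsilyl)oxy]-N-methoxy-6-[(4-methoxybenzyl)oxy]-N-methyl-3-{[(tert-butyldiphenylsilyl)oxy]methyl}hex-2-enamide | CC(C)(C)[Si](C)(C)O[C@@H](COCc1ccc(OC)cc1)C/C(CO[Si](c2ccccc2)(c2ccccc2)C(C)(C)C)=C\C(=O)N(C)OC | intermediate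
12 | (2E,5R)-5-[(tert-butyldimethylsilyl)oxy]-6-[(4-methoxybenzyl)oxy]-3-{[(tert-butyldiphenylsilyl)oxy]methyl}hex-2-enal | CC(C)(C)[Si](C)(C)O[C@@H](COCc1ccc(OC)cc1)C/C(CO[Si](c2ccccc2)(c2ccccc2)C(C)(C)C)=C\C=O | intermediate
13 | methyl 3-methylbut-2-enoate | COC(=O)C=C(C)C | starting material
14 | [(1-methoxy-3-methylbuta-1,3-dien-1-yl)oxy]trimethylsilane | C=C(C)C=C(OC)O[Si](C)(C)C | intermediate
15 | methyl (2Z,5S,6E,9R)-9-[(tert-butyldimethylsilyl)oxy]-5-hydroxy-10-[(4-methoxybenzyl)oxy]-3-methyl-7-{[(tert-butyldiphenylsilyl)oxy]methyl}deca-2,6-dienoate (formed in the flask, step 9) | CC(C)(C)[Si](C)(C)O[C@@H](COCc1ccc(OC)cc1)C/C(CO[Si](c2ccccc2)(c2ccccc2)C(C)(C)C)=C\[C@@H](O)C/C(C)=C\C(=O)OC | intermediate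
16 | methyl (2E,5S,6E,9R)-9-[(tert-butyldimethylsilyl)oxy]-5-hydroxy-10-[(4-methoxybenzyl)oxy]-3-methyl-7-{[(tert-butyldiphenylsilyl)oxy]methyl}deca-2,6-dienoate (formed in the flask, step 9) | CC(C)(C)[Si](C)(C)O[C@@H](COCc1ccc(OC)cc1)C/C(CO[Si](c2ccccc2)(c2ccccc2)C(C)(C)C)=C\[C@@H](O)C/C(C)=C/C(=O)OC | intermediate
17 | (6S)-6-[(1E,4R)-4-[(tert-butyldimethylsilyl)oxy]-5-[(4-methoxybenzyl)oxy]-2-{[(tert-butyldiphenylsilyl)oxy]methyl}pent-1-en-1-yl]-4-methyl-5,6-dihydro-2H-pyran-2-one | CC(C)(C)[Si](C)(C)O[C@@H](COCc1ccc(OC)cc1)C/C(CO[Si](c2ccccc2)(c2ccccc2)C(C)(C)C)=C\[C@@H]3CC(C)=CC(=O)O3 | intermediate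
18 | (2Z,5S,6E,9R)-9-[(tert-butyldimethylsilyl)oxy]-5-hydroxy-N-methoxy-10-[(4-methoxybenzyl)oxy]-N,3-dimethyl-7-{[(tert-butyldiphenylsilyl)oxy]methyl}deca-2,6-dienamide | CC(C)(C)[Si](C)(C)O[C@@H](COCc1ccc(OC)cc1)C/C(CO[Si](c2ccccc2)(c2ccccc2)C(C)(C)C)=C\[C@@H](O)C/C(C)=C\C(=O)N(C)OC | intermediate
19 | (2Z,5S,6E,9R)-5-acetoxy-9-[(tert-butyldimethylsilyl)oxy]-N-methoxy-10-[(4-methoxybenzyl)oxy]-N,3-dimethyl-7-{[(tert-butyldiphenylsilyl)oxy]methyl}deca-2,6-dienamide | CC(C)(C)[Si](C)(C)O[C@@H](COCc1ccc(OC)cc1)C/C(CO[Si](c2ccccc2)(c2ccccc2)C(C)(C)C)=C\[C@@H](OC(C)=O)C/C(C)=C\C(=O)N(C)OC | intermediate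
20 | (2Z,5S,6E,9R)-5-acetoxy-9-[(tert-butyldimethylsilyl)oxy]-10-hydroxy-N-methoxy-N,3-dimethyl-7-{[(tert-butyldiphenylsilyl)oxy]methyl}deca-2,6-dienamide | CC(C)(C)[Si](C)(C)O[C@@H](CO)C/C(CO[Si](c1ccccc1)(c1ccccc1)C(C)(C)C)=C\[C@@H](OC(C)=O)C/C(C)=C\C(=O)N(C)OC | intermediate
21 | (2Z,5S,6E,9R)-5-acetoxy-9-[(tert-butyldimethylsilyl)oxy]-N-methoxy-N,3-dimethyl-10-oxo-7-{[(tert-butyldiphenylsilyl)oxy]methyl}deca-2,6-dienamide | CC(C)(C)[Si](C)(C)O[C@@H](C=O)C/C(CO[Si](c1ccccc1)(c1ccccc1)C(C)(C)C)=C\[C@@H](OC(C)=O)C/C(C)=C\C(=O)N(C)OC | intermediate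
22 | methyl acrylate | C=CC(=O)OC | starting material
23 | methyl (4R,6E,8S,10Z)-8-acetoxy-4-[(tert-butyldimethylsilyl)oxy]-3-hydroxy-12-[methoxy(methyl)amino]-10-methyl-2-methylidene-12-oxo-6-{[(tert-butyldiphenylsilyl)oxy]methyl}dodeca-6,10-dienoate (both C3 epimers) | CC(C)(C)[Si](C)(C)O[C@@H](C(O)C(=C)C(=O)OC)C/C(CO[Si](c1ccccc1)(c1ccccc1)C(C)(C)C)=C\[C@@H](OC(C)=O)C/C(C)=C\C(=O)N(C)OC | intermediate
24 | methyl (2Z,4R,6E,8S,10Z)-8-acetoxy-2-(bromomethyl)-4-[(tert-butyldimethylsilyl)oxy]-12-[methoxy(methyl)amino]-10-methyl-12-oxo-6-{[(tert-butyldiphenylsilyl)oxy]methyl}dodeca-2,6,10-trienoate | CC(C)(C)[Si](C)(C)O[C@@H](/C=C(\CBr)C(=O)OC)C/C(CO[Si](c1ccccc1)(c1ccccc1)C(C)(C)C)=C\[C@@H](OC(C)=O)C/C(C)=C\C(=O)N(C)OC | intermediate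
25 | methyl (2Z,4R,6E,8S,10Z)-8-acetoxy-2-(bromomethyl)-4-[(tert-butyldimethylsilyl)oxy]-10-methyl-12-oxo-6-{[(tert-butyldiphenylsilyl)oxy]methyl}dodeca-2,6,10-trienoate | CC(C)(C)[Si](C)(C)O[C@@H](/C=C(\CBr)C(=O)OC)C/C(CO[Si](c1ccccc1)(c1ccccc1)C(C)(C)C)=C\[C@@H](OC(C)=O)C/C(C)=C\C=O | intermediate
26 | methyl 2-[(1S,2R,3Z,6S,7E,10R)-6-acetoxy-10-[(tert-butyldimethylsilyl)oxy]-2-hydroxy-4-methyl-8-{[(tert-butyldiphenylsilyl)oxy]methyl}cyclodeca-3,7-dien-1-yl]prop-2-enoate (formed in the flask, step 17) | CC(C)(C)[Si](C)(C)O[C@@H]1C/C(CO[Si](c2ccccc2)(c2ccccc2)C(C)(C)C)=C\[C@@H](OC(C)=O)C/C(C)=C\[C@@H](O)[C@@H]1C(=C)C(=O)OC | intermediate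
27 | (2S,6R,7S,8R)-2-acetoxy-8-[(tert-butyldimethylsilyl)oxy]-14-[(tert-butyldiphenylsilyl)oxy]germacra-1(10),4,11(13)-trien-12,6-olide, ring-cis alkenes | CC(C)(C)[Si](C)(C)O[C@@H]1C/C(CO[Si](c3ccccc3)(c3ccccc3)C(C)(C)C)=C\[C@@H](OC(C)=O)C/C(C)=C\[C@H]2OC(=O)C(=C)[C@@H]21 | intermediate
28 | (2S,6R,7R,8R)-2-acetoxy-8-hydroxy-14-[(tert-butyldiphenylsilyl)oxy]germacra-1(10),4,11(13)-trien-12,6-olide, ring-cis alkenes | O[C@@H]1C/C(CO[Si](c3ccccc3)(c3ccccc3)C(C)(C)C)=C\[C@@H](OC(C)=O)C/C(C)=C\[C@H]2OC(=O)C(=C)[C@@H]21 | intermediate
29 | (2S,6R,7R,8R)-2-acetoxy-8-(methacryloyloxy)-14-[(tert-butyldiphenylsilyl)oxy]germacra-1(10),4,11(13)-trien-12,6-olide, ring-cis alkenes | C=C(C)C(=O)O[C@@H]1C/C(CO[Si](c3ccccc3)(c3ccccc3)C(C)(C)C)=C\[C@@H](OC(C)=O)C/C(C)=C\[C@H]2OC(=O)C(=C)[C@@H]21 | intermediate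
30 | (2S,6R,7R,8R)-2-acetoxy-14-hydroxy-8-(methacryloyloxy)germacra-1(10),4,11(13)-trien-12,6-olide, ring-cis alkenes (CNP0138477.1) | C=C(C)C(=O)O[C@@H]1C/C(CO)=C\[C@@H](OC(C)=O)C/C(C)=C\[C@H]2OC(=O)C(=C)[C@@H]21 | target

## Step count and least certain steps

Total: 20 steps. Longest linear sequence: 19 steps (steps 1–7 and 9–20; step 8 is a one-step side branch).

**Step 9 (key step).** The most likely failures are slow or poorly face-selective addition, because a weak Lewis acid meets a hindered β,β-disubstituted enal, and incomplete funnelling of the non-lactonisable isomer, because thiolate addition to a fully substituted β-carbon is slow. Isomerisation of the enal before C–C bond formation is a lesser risk. The fallback sets out from 12 and returns at 17. Keck-type asymmetric methallylation of 12 with (S)-BINOL, Ti(OiPr)4 and tributyl(2-methylallyl)stannane would give the (S)-homoallylic alcohol F1. Acryloyl chloride and iPr2NEt would give its acrylate F2. Ring-closing metathesis with the second-generation Grubbs catalyst (H2IMes)(PCy3)Cl2Ru=CHPh would close the dihydropyranone 17, whose ring again forces the cis geometry.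

**Step 17.** The most likely failure is poor control of relative configuration, either syn addition at C6/C7 or attack on the other face of C7 relative to C8. The allylchromium geometry, the chair preference and the ring strain of the forming macrocycle may not point the same way. Oligomerisation and vinylogous β-elimination of the silyloxy group are further risks. The fallback sets out from 25 and returns at 26 and thus 27. The closure is run with Mn, Me3SiCl and catalytic CrCl2 so that the C6 alkoxide is trapped as its silyl ether before it can lactonise, giving the C6-epimeric trimethylsilyl ether F3. Mild acid desilylation and immediate Dess–Martin oxidation would give the C6 ketone F4. Reduction with NaBH4/CeCl3·7H2O, or with an oxazaborolidine-catalysed borane reduction chosen for the 6R carbinol, would return 26 for lactonisation. C6 is then set by reduction and not by the C–C bond formation. An error at C7 is not repaired by this sequence.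

**Step 16.** The most likely failure is hydride transfer to the 2-(bromomethyl)enoate (SN2′ reduction) competing with amide reduction, because that unit is a strong electrophile. The fallback sets out from 23 and returns at 25. The Schwartz reduction is moved ahead of the bromination: Cp2Zr(H)Cl (one extra equivalent for the hydroxyl) would convert 23 into the hydroxy enal F5, and NBS/Me2S would then give 25, so the hydride never meets the allylic bromide.

**Step 14.** The most likely failure is slow coupling of the hindered α-silyloxy aldehyde, which gives the amine time to epimerise C8. The fallback sets out from 21 and returns at 23. Methyl propiolate is hydroaluminated with iBu2AlH and N-methylmorpholine N-oxide to methyl 2-(diisobutylalumanyl)prop-2-enoate F6. This vinylalane adds to 21 at 0 °C and gives the same adduct 23 without an amine base.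

**Step 4.** The most likely failures are loss of regiocontrol in making dienolate 5, by partial deprotonation at the silyloxymethyl carbon, and reduced rate or selectivity with this bulky dienolate. The fallback sets out from 6 and returns at 9. The same copper catalyst with commercial 1-methoxy-1,3-bis(trimethylsilyloxy)buta-1,3-diene would give methyl (R)-5-hydroxy-6-[(4-methoxybenzyl)oxy]-3-oxohexanoate F7. K2CO3 in MeOH and acidification would close it to (R)-4-hydroxy-6-{[(4-methoxybenzyl)oxy]methyl}-5,6-dihydro-2H-pyran-2-one F8. Tf2O and iPr2NEt would give the enol triflate F9. Stille coupling with Bu3SnCH2OH, Pd(PPh3)4 (zerovalent palladium) and LiCl would give the 4-(hydroxymethyl) lactone F10, and TBDPSCl with imidazole would give 9.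

## Further compounds

F1 | step 9 | (2E,4S,7R)-7-[(tert-butyldimethylsilyl)oxy]-8-[(4-methoxybenzyl)oxy]-2-methyl-5-{[(tert-butyldiphenylsilyl)oxy]methyl}... homoallylic alcohol from methallylation of 12 (C2–OH, S) | CC(C)(C)[Si](C)(C)O[C@@H](COCc1ccc(OC)cc1)C/C(CO[Si](c2ccccc2)(c2ccccc2)C(C)(C)C)=C\[C@@H](O)CC(C)=C
F2 | step 9 | acrylate ester of F1 | CC(C)(C)[Si](C)(C)O[C@@H](COCc1ccc(OC)cc1)C/C(CO[Si](c2ccccc2)(c2ccccc2)C(C)(C)C)=C\[C@@H](OC(=O)C=C)CC(C)=C
F3 | step 17 | C6-epimeric macrocyclic hydroxy ester as its trimethylsilyl ether | CC(C)(C)[Si](C)(C)O[C@@H]1C/C(CO[Si](c2ccccc2)(c2ccccc2)C(C)(C)C)=C\[C@@H](OC(C)=O)C/C(C)=C\[C@H](O[Si](C)(C)C)[C@@H]1C(=C)C(=O)OC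
F4 | step 17 | macrocyclic C6 ketone (methyl 2-substituted acrylate on C7) | CC(C)(C)[Si](C)(C)O[C@@H]1C/C(CO[Si](c2ccccc2)(c2ccccc2)C(C)(C)C)=C\[C@@H](OC(C)=O)C/C(C)=C\C(=O)[C@@H]1C(=C)C(=O)OC
F5 | step 16 | hydroxy enal (Morita–Baylis–Hillman alcohol with C6 aldehyde) | CC(C)(C)[Si](C)(C)O[C@@H](C(O)C(=C)C(=O)OC)C/C(CO[Si](c1ccccc1)(c1ccccc1)C(C)(C)C)=C\[C@@H](OC(C)=O)C/C(C)=C\C=O
F6 | step 14 | methyl 2-(diisobutylalumanyl)prop-2-enoate | C=C(C(=O)OC)[Al](CC(C)C)CC(C)C
F7 | step 4 | methyl (R)-5-hydroxy-6-[(4-methoxybenzyl)oxy]-3-oxohexanoate | COC(=O)CC(=O)C[C@@H](O)COCc1ccc(OC)cc1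
F8 | step 4 | (R)-4-hydroxy-6-{[(4-methoxybenzyl)oxy]methyl}-5,6-dihydro-2H-pyran-2-one | COc1ccc(COC[C@H]2CC(O)=CC(=O)O2)cc1
F9 | step 4 | (R)-6-{[(4-methoxybenzyl)oxy]methyl}-2-oxo-5,6-dihydro-2H-pyran-4-yl trifluoromethanesulfonate | COc1ccc(COC[C@H]2CC(OS(=O)(=O)C(F)(F)F)=CC(=O)O2)cc1
F10 | step 4 | (R)-4-(hydroxymethyl)-6-{[(4-methoxybenzyl)oxy]methyl}-5,6-dihydro-2H-pyran-2-one | COc1ccc(COC[C@H]2CC(CO)=CC(=O)O2)cc1
A1 | alternative 1 | 2,14-diacetate of the target skeleton (O8 methacrylate) | C=C(C)C(=O)O[C@@H]1C/C(COC(C)=O)=C\[C@@H](OC(C)=O)C/C(C)=C\[C@H]2OC(=O)C(=C)[C@@H]21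
A2 | alternative 1 | ring diene with exocyclic C10=C14 and ring-cis C1=C2 (O8 methacrylate, 12,6-olide) | C=C(C)C(=O)O[C@@H]1CC(=C)/C=C\C/C(C)=C\[C@H]2OC(=O)C(=C)[C@@H]21
A3 | alternative 2 | bis-lactone (C11 lactonised to O6 and to O8; O2 acetate, O14 TBDPS) | O=C1O[C@@H]2C/C(CO[Si](c4ccccc4)(c5ccccc5)C(C)(C)C)=C\[C@@H](OC(C)=O)C/C(C)=C\[C@H]3OC(=O)[C@H]1[C@H]23
A4 | alternative 2 | C8 hydrogen malonate of the ring 4,6-diene (O2 acetate, O14 TBDPS) | OC(=O)CC(=O)O[C@@H]1C/C(CO[Si](c2ccccc2)(c2ccccc2)C(C)(C)C)=C\[C@@H](OC(C)=O)C/C(C)=C\C=C/1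
A5 | alternative 3 | ten-membered dienone (C6 ketone, free O14, O8 PMB, O2 TBS) | COc1ccc(cc1)CO[C@@H]2C/C(CO)=C\[C@@H](O[Si](C)(C)C(C)(C)C)C/C(C)=C\C(=O)C2
A6 | alternative 3 | cis-fused bicyclic epoxy alcohol (C1–C6 bond, C6 tertiary alcohol, spiro-epoxide at C10) | O[C@@]12C=C(C)C[C@H](O[Si](C)(C)C(C)(C)C)[C@@H]1[C@@]3(CO3)C[C@@H](OCc4ccc(OC)cc4)C2
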